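**Retrosynthetic overview**

1. Target ⇐ protected epicatechin trimer (4β→6, then 4β→8) by hydrogenolysis of 21 benzyl ethers and three bromine caps, after the three gallates are put on and three silyl ethers taken off.
2. Key disconnection: in the terminal unit the bond O1–C8a (ring C) and the interflavan bond C4(middle unit)–C8 are cut together, which leads back to a mixed ether in which C4 of the middle unit is bound to the C2 oxygen of an open-chain 2-fluoroaryl fragment.
3. Enabling feature: C8a (bearing O1) and C8 (bearing the interflavan bond) are neighbouring carbons of ring A of the terminal unit, so an aryne across C8–C8a takes the tethered oxygen at C8a and leaves a carbanion at C8; C4 of the middle unit is a 2,4,6-trioxygenated benzylic carbon that leaves the resulting oxonium as a cation and is caught at C8.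
4. The mixed ether ⇐ 4β→6 dimer thioether (two (−)-epicatechin units joined by Friedel–Crafts coupling, with orthogonal O-alkyl and S-aryl groups at C4 and bromine caps) + open-chain alcohol (from 1,3,5-trifluorobenzene, methyl (R)-glycidate and an aryl Grignard reagent, with a Felkin reduction).
5. Ring order: all rings of the upper and middle units come from (−)-epicatechin; ring C of the terminal unit is the only ring that is made, and it is closed in step 15.

Key step: step 15

Assumption: methyl (R)-glycidate, 4-bromo-1,2-bis(benzyloxy)benzene and 3,4,5-tris(benzyloxy)benzoyl chloride are bought. "Tetra-O-benzyl" always means the 5,7,3',4' ethers. The C3 oxygen of the open-chain fragment is made a triisopropylsilyl ether so that it is a poorer aryne trap than the dialkyl ether oxygen.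

**Step 1**
Reactants: 1 (−)-epicatechin
Product: 2 5,7,3',4'-tetra-O-benzyl-(−)-epicatechin
Conditions: BnBr (4.4 equiv), K2CO3, DMF, 0 °C → rt
Reagents that add atoms: benzyl bromide, BrCc1ccccc1
Why: Williamson ether synthesis: the four phenols are deprotonated by K2CO3 and benzylated while the far less acidic secondary alcohol at C3 stays free and no stereocenter is touched.

**Step 2**
Reactants: 2 5,7,3',4'-tetra-O-benzyl-(−)-epicatechin
Product: 3 3-O-TBS-tetra-O-benzyl-(−)-epicatechin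
Conditions: TBSCl, imidazole, DMF, rt
Reagents that add atoms: tert-butyldimethylsilyl chloride, CC(C)(C)[Si](C)(C)Cl
Why: Imidazole-promoted silylation of the only free hydroxyl group gives a silyl ether that should be stable to the Lewis acids, silver salt and lithium amide used later.

**Step 3**
Reactants: 3 3-O-TBS-tetra-O-benzyl-(−)-epicatechin
Product: 4 4β-(2-ethoxyethoxy)-3-O-TBS-tetra-O-benzylepicatechin (2,3-cis, 3,4-trans)
Conditions: DDQ (2 equiv), 2-ethoxyethanol (5 equiv), CH2Cl2, rt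
Reagents that add atoms: 2-ethoxyethanol, CCOCCO
Why: DDQ benzylic oxidation (hydride abstraction at C4 to a cation stabilized by the 5,7-dialkoxy ring A) followed by capture by the alcohol anti to the 3-silyloxy group should set the new C4 stereocenter as 4β.

**Step 4**
Reactants: 4 4β-(2-ethoxyethoxy)-3-O-TBS-tetra-O-benzylepicatechin
Product: 5 6,8-dibromo-4β-(2-ethoxyethoxy)-3-O-TBS-tetra-O-benzylepicatechin
Conditions: NBS (2.2 equiv), NaHCO3, CH2Cl2, −20 °C → rt
Reagents that add atoms: N-bromosuccinimide, O=C1CCC(=O)N1Br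
Why: Electrophilic aromatic bromination at C6 and C8, the two most electron-rich positions, caps ring A of the future upper unit so that it cannot act as a nucleophile.

**Step 5**
Reactants: 4 4β-(2-ethoxyethoxy)-3-O-TBS-tetra-O-benzylepicatechin
Product: 6 8-bromo-4β-(2-ethoxyethoxy)-3-O-TBS-tetra-O-benzylepicatechin
Conditions: NBS (1.0 equiv), NaHCO3, CH2Cl2, −78 → −20 °C
Reagents that add atoms: N-bromosuccinimide, O=C1CCC(=O)N1Br
Why: Electrophilic aromatic bromination with one equivalent should go to C8, which is less shielded than C6 (flanked by two benzyloxy groups), so C6 stays free as the later nucleophilic site.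

**Step 6**
Reactants: 6 8-bromo-4β-(2-ethoxyethoxy)-3-O-TBS-tetra-O-benzylepicatechin
Product: 7 8-bromo-4β-(2,6-dimethylphenylthio)-3-O-TBS-tetra-O-benzylepicatechin
Conditions: 2,6-Me2C6H3SH (2 equiv), BF3·OEt2, CH2Cl2, −78 °C
Reagents that add atoms: 2,6-dimethylbenzenethiol, Cc1cccc(C)c1S
Why: Lewis-acid SN1 exchange at C4 through the flavan-4-yl cation: the thiol adds anti to the 3-silyloxy group and gives the 4β-thioether, which hard Lewis acids should leave alone.

**Step 7**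
Reactants: 5 6,8-dibromo-4β-(2-ethoxyethoxy)-3-O-TBS-tetra-O-benzylepicatechin; 7 8-bromo-4β-(2,6-dimethylphenylthio)-3-O-TBS-tetra-O-benzylepicatechin
Product: 8 dimer thioether 6,8-dibromo-3-O-TBS-tetra-O-benzylepicatechin-(4β→6)-[8-bromo-4β-(2,6-dimethylphenylthio)-3-O-TBS-tetra-O-benzylepicatechin]
Conditions: BF3·OEt2, MS 4 Å, CH2Cl2, −78 → −40 °C
Reagents that add atoms: none
Why: Friedel–Crafts alkylation: BF3·OEt2 ionizes only the C4–O bond of 5, and the cation is attacked by C6 of 7 (C8 is blocked by bromine, 5 cannot attack itself) anti to the 3-silyloxy group, which should set C4 of the upper unit as 4β.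

**Step 8**
Reactants: 9 1,3,5-trifluorobenzene
Product: 10 1,3-bis(benzyloxy)-5-fluorobenzene
Conditions: BnOH (2.2 equiv), NaH, NMP, 0 → 100 °C
Reagents that add atoms: benzyl alcohol, OCc1ccccc1
Why: Twofold nucleophilic aromatic substitution (SNAr): each fluorine is activated by the two others, and after two alkoxy groups are in place the last fluorine is too deactivated to react.

**Step 9**
Reactants: 10 1,3-bis(benzyloxy)-5-fluorobenzene; 11 methyl (R)-glycidate
Product: 14 methyl (2R)-3-[2,4-bis(benzyloxy)-6-fluorophenyl]-2-hydroxypropanoate, via aryllithium 12 (not isolated), via arylmagnesium bromide 13 (not isolated)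
Conditions: lithium 2,2,6,6-tetramethylpiperidide (LiTMP, from the amine and n-BuLi), THF, −78 °C; MgBr2·OEt2; CuI (10 mol%), 11, −78 → −30 °C; aq NH4Cl
Reagents that add atoms: none
Why: Ortho-lithiation by the lithium amide at the most acidic C–H (between F and OBn), transmetalation to magnesium and copper-catalysed SN2 opening of the epoxide at its CH2 terminus leave the stereocenter of 11 untouched and give the (R)-α-hydroxy ester.

**Step 10**
Reactants: 14 methyl (2R)-3-[2,4-bis(benzyloxy)-6-fluorophenyl]-2-hydroxypropanoate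
Product: 15 methyl (2R)-3-[2,4-bis(benzyloxy)-6-fluorophenyl]-2-(triisopropylsilyloxy)propanoate
Conditions: TIPSOTf, 2,6-lutidine, CH2Cl2, 0 °C
Reagents that add atoms: triisopropylsilyl triflate, CC(C)[Si](C(C)C)(C(C)C)OS(=O)(=O)C(F)(F)F
Why: Silylation of the secondary alcohol with a silyl triflate; the bulky triisopropylsilyl group makes this oxygen a poor nucleophile in step 15 and a good Felkin control element in step 13.

**Step 11**
Reactants: 15 methyl (2R)-3-[2,4-bis(benzyloxy)-6-fluorophenyl]-2-(triisopropylsilyloxy)propanoate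
Product: 16 (2R)-3-[2,4-bis(benzyloxy)-6-fluorophenyl]-N-methoxy-N-methyl-2-(triisopropylsilyloxy)propanamide
Conditions: MeNH(OMe)·HCl, i-PrMgCl, THF, −20 → 0 °C
Reagents that add atoms: N,O-dimethylhydroxylamine hydrochloride, CNOC.Cl
Why: Weinreb amide formation by aminolysis of the ester with the chloromagnesium amide, under which the α-stereocenter should not be enolized.

**Step 12**
Reactants: 16 (2R)-3-[2,4-bis(benzyloxy)-6-fluorophenyl]-N-methoxy-N-methyl-2-(triisopropylsilyloxy)propanamide; 17 4-bromo-1,2-bis(benzyloxy)benzene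
Product: 19 (2R)-1-[3,4-bis(benzyloxy)phenyl]-3-[2,4-bis(benzyloxy)-6-fluorophenyl]-2-(triisopropylsilyloxy)propan-1-one, via arylmagnesium bromide 18 (not isolated)
Conditions: 17, Mg, THF; then 16, THF, 0 °C → rt; aq NH4Cl
Reagents that add atoms: none
Why: Grignard addition to a Weinreb amide stops at the ketone because the chelated tetrahedral intermediate survives until work-up.

**Step 13**
Reactants: 19 (2R)-1-[3,4-bis(benzyloxy)phenyl]-3-[2,4-bis(benzyloxy)-6-fluorophenyl]-2-(triisopropylsilyloxy)propan-1-one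
Product: 20 (1R,2R)-1-[3,4-bis(benzyloxy)phenyl]-3-[2,4-bis(benzyloxy)-6-fluorophenyl]-2-(triisopropylsilyloxy)propan-1-ol
Conditions: LiBH(s-Bu)3, THF, −78 °C; aq NH4Cl
Reagents that add atoms: none
Why: Felkin–Anh reduction: the bulky, non-chelating hydride attacks the aryl ketone anti to the α-silyloxy group and should give the syn alcohol, which sets the carbinol carbon (the future C2) as R.

**Step 14**
Reactants: 8 dimer thioether; 20 (1R,2R)-1-[3,4-bis(benzyloxy)phenyl]-3-[2,4-bis(benzyloxy)-6-fluorophenyl]-2-(triisopropylsilyloxy)propan-1-ol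
Product: 21 mixed ether: the dimer of 8 whose lower unit carries at C4 (4β) the C1 oxygen of 20 in place of the arylthio group
Conditions: AgBF4, 2,6-di-tert-butyl-4-methylpyridine, MS 4 Å, CH2Cl2, −60 → −20 °C, dark
Reagents that add atoms: none
Why: Silver-assisted SN1 etherification (thiophilic activation): the silver cation of AgBF4 binds sulfur and removes the thiolate, the flavan-4-yl cation is captured by the alcohol oxygen of 20 anti to the 3-silyloxy group, which should set the C4–O bond as 4β, and the hindered pyridine keeps the acid-labile ether from re-ionizing.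

**Step 15**
Reactants: 21 mixed ether
Product: 25 protected trimer 6,8-dibromo-3-O-TBS-tetra-O-benzylepicatechin-(4β→6)-8-bromo-3-O-TBS-tetra-O-benzylepicatechin-(4β→8)-3-O-TIPS-tetra-O-benzylepicatechin, via lithiated fluoroarene 22 (not isolated), via aryne 23 (not isolated), via oxonium ylide 24 (not isolated)
Conditions: LiTMP (3 equiv, from the amine and n-BuLi), Et2O, −78 °C, then → 0 °C; aq NH4Cl
Reagents that add atoms: none
Why: Proposed new method: deprotonation of the C–H between F and OBn and loss of LiF give the C8–C8a aryne 23, the tethered ether oxygen (the C2 oxygen of the terminal unit) adds at C8a to form the cyclic aryl oxonium ylide 24, and heterolysis of its C4–O bond releases the 2,4,6-trioxygenated flavan-4-yl cation next to the C8 carbanion, which collapses to the C4–C8 bond, a net insertion of the aryne into the C4–O sigma bond. The closest known reaction types are the intramolecular trapping of arynes by tethered silyl ethers with O-to-C silyl shift, aryne insertions into sigma bonds in general, the alkoxide–aryne cyclization to chromans and the Lewis-acid C4-arylation of 4-alkoxyflavans. Ring C of the terminal unit closes by 6-exo attack of oxygen on the in-plane orbital of the aryne carbon C8a. C4 of the middle unit is re-formed with retention, because oxygen leaves and C8 arrives on the same β face inside the ion pair and the α-oriented 3-OTBS group shields the other face, so the 3,4-trans (4β) bond should result, while C2 and C3 of the terminal unit are not touched. The step needs lithiation next to fluorine (ortho-fluorine acidifies more than ortho-alkoxy toward a lithium amide), attack at C8a by the dialkyl ether oxygen and not by the shielded, weakly basic silyl ether oxygen (six- against five-membered closure), and cleavage of C4–O and not C2–O (only C4 gives a trioxygenated benzylic cation). The 4→8 regiochemistry is then fixed by the tether, since the carbanion can only sit at C8.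

**Step 16**
Reactants: 25 protected trimer
Product: 26 trimer triol (25 without its three silyl groups)
Conditions: TBAF, THF, rt → 45 °C
Reagents that add atoms: none
Why: Fluoride-mediated desilylation (strong Si–F bond) should free the three secondary alcohols without touching benzyl ethers, aryl bromides or the interflavan bonds.

**Step 17**
Reactants: 26 trimer triol; 27 3,4,5-tris(benzyloxy)benzoyl chloride (three equivalents enter the product)
Product: 28 tris(3,4,5-tri-O-benzylgalloyl) ester of 26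
Conditions: 27 (6 equiv), DMAP, pyridine, CH2Cl2, rt → 40 °C
Reagents that add atoms: 3,4,5-tris(benzyloxy)benzoyl chloride, O=C(Cl)c1cc(OCc2ccccc2)c(OCc2ccccc2)c(OCc2ccccc2)c1
Why: DMAP-catalysed threefold acylation: each of the three C3 alcohols takes up one molecule of acid chloride 27 through its N-acylpyridinium salt, so three tri-O-benzylgalloyl groups are transferred and three equivalents of HCl are bound by pyridine; no stereocenter is involved.

**Step 18**
Reactants: 28 tris(3,4,5-tri-O-benzylgalloyl) ester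
Product: 29 (−)-epicatechin 3-O-gallate-(4β→6)-(−)-epicatechin 3-O-gallate-(4β→8)-(−)-epicatechin 3-O-gallate (CNP0183218.1)
Conditions: H2 (1 atm), Pd(OH)2/C, NaOAc (3.3 equiv), THF/MeOH, rt
Reagents that add atoms: none
Why: Heterogeneous hydrogenolysis should cleave the 21 benzyl ethers and reduce the three aryl bromides in one operation, the acetate taking up HBr so that the acid-labile interflavan bonds and the gallate esters survive.

**Compound list**

1 | (−)-epicatechin, (2R,3R) | O[C@@H]1Cc2c(O)cc(O)cc2O[C@@H]1c1ccc(O)c(O)c1 | starting material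
2 | 5,7,3',4'-tetra-O-benzyl-(−)-epicatechin, (2R,3R) | O[C@@H]1Cc2c(OCc3ccccc3)cc(OCc3ccccc3)cc2O[C@@H]1c1ccc(OCc2ccccc2)c(OCc2ccccc2)c1 | intermediate
3 | 3-O-TBS-tetra-O-benzyl-(−)-epicatechin, (2R,3R) | CC(C)(C)[Si](C)(C)O[C@@H]1Cc2c(OCc3ccccc3)cc(OCc3ccccc3)cc2O[C@@H]1c1ccc(OCc2ccccc2)c(OCc2ccccc2)c1 | intermediate
4 | 4β-(2-ethoxyethoxy)-3-O-TBS-tetra-O-benzylepicatechin (2,3-cis, 3,4-trans) | CC(C)(C)[Si](C)(C)O[C@@H]1[C@@H](OCCOCC)c2c(OCc3ccccc3)cc(OCc3ccccc3)cc2O[C@@H]1c1ccc(OCc2ccccc2)c(OCc2ccccc2)c1 | intermediate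
5 | 6,8-dibromo derivative of 4 | CC(C)(C)[Si](C)(C)O[C@@H]1[C@@H](OCCOCC)c2c(OCc3ccccc3)c(Br)c(OCc3ccccc3)c(Br)c2O[C@@H]1c1ccc(OCc2ccccc2)c(OCc2ccccc2)c1 | intermediate
6 | 8-bromo derivative of 4 | CC(C)(C)[Si](C)(C)O[C@@H]1[C@@H](OCCOCC)c2c(OCc3ccccc3)cc(OCc3ccccc3)c(Br)c2O[C@@H]1c1ccc(OCc2ccccc2)c(OCc2ccccc2)c1 | intermediate
7 | 8-bromo-4β-(2,6-dimethylphenylthio)-3-O-TBS-tetra-O-benzylepicatechin | CC(C)(C)[Si](C)(C)O[C@@H]1[C@@H](Sc2c(C)cccc2C)c2c(OCc3ccccc3)cc(OCc3ccccc3)c(Br)c2O[C@@H]1c1ccc(OCc2ccccc2)c(OCc2ccccc2)c1 | intermediate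
8 | dimer thioether: upper unit 6,8-dibromo-3-O-TBS-tetra-O-benzylepicatechin bound by C4 (4β) to C6 of lower unit 8-bromo-4β-(2,6-dimethylphenylthio)-3-O-TBS-tetra-O-benzylepicatechin | CC(C)(C)[Si](C)(C)O[C@@H]1[C@@H](c2c(OCc4ccccc4)c(Br)c3c(c2OCc2ccccc2)[C@H](Sc2c(C)cccc2C)[C@@H](O[Si](C)(C)C(C)(C)C)[C@@H](c2ccc(OCc4ccccc4)c(OCc4ccccc4)c2)O3)c2c(OCc3ccccc3)c(Br)c(OCc3ccccc3)c(Br)c2O[C@@H]1c1ccc(OCc2ccccc2)c(OCc2ccccc2)c1 | intermediate
9 | 1,3,5-trifluorobenzene | Fc1cc(F)cc(F)c1 | starting material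
10 | 1,3-bis(benzyloxy)-5-fluorobenzene | Fc1cc(OCc2ccccc2)cc(OCc2ccccc2)c1 | intermediate
11 | methyl (R)-glycidate | COC(=O)[C@H]1CO1 | starting material
12 | [2,4-bis(benzyloxy)-6-fluorophenyl]lithium (not isolated) | [Li]c1c(F)cc(OCc2ccccc2)cc1OCc1ccccc1 | intermediate
13 | [2,4-bis(benzyloxy)-6-fluorophenyl]magnesium bromide (not isolated) | Br[Mg]c1c(F)cc(OCc2ccccc2)cc1OCc1ccccc1 | intermediate
14 | methyl (2R)-3-[2,4-bis(benzyloxy)-6-fluorophenyl]-2-hydroxypropanoate | COC(=O)[C@H](O)Cc1c(F)cc(OCc2ccccc2)cc1OCc1ccccc1 | intermediate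
15 | methyl (2R)-3-[2,4-bis(benzyloxy)-6-fluorophenyl]-2-(triisopropylsilyloxy)propanoate | COC(=O)[C@H](O[Si](C(C)C)(C(C)C)C(C)C)Cc1c(F)cc(OCc2ccccc2)cc1OCc1ccccc1 | intermediate
16 | (2R)-3-[2,4-bis(benzyloxy)-6-fluorophenyl]-N-methoxy-N-methyl-2-(triisopropylsilyloxy)propanamide | CON(C)C(=O)[C@H](O[Si](C(C)C)(C(C)C)C(C)C)Cc1c(F)cc(OCc2ccccc2)cc1OCc1ccccc1 | intermediate
17 | 4-bromo-1,2-bis(benzyloxy)benzene | Brc1ccc(OCc2ccccc2)c(OCc2ccccc2)c1 | starting material
18 | [3,4-bis(benzyloxy)phenyl]magnesium bromide (not isolated) | Br[Mg]c1ccc(OCc2ccccc2)c(OCc2ccccc2)c1 | intermediate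
19 | (2R)-1-[3,4-bis(benzyloxy)phenyl]-3-[2,4-bis(benzyloxy)-6-fluorophenyl]-2-(triisopropylsilyloxy)propan-1-one | O=C(c1ccc(OCc2ccccc2)c(OCc2ccccc2)c1)[C@H](O[Si](C(C)C)(C(C)C)C(C)C)Cc1c(F)cc(OCc2ccccc2)cc1OCc1ccccc1 | intermediate
20 | (1R,2R)-1-[3,4-bis(benzyloxy)phenyl]-3-[2,4-bis(benzyloxy)-6-fluorophenyl]-2-(triisopropylsilyloxy)propan-1-ol | O[C@H](c1ccc(OCc2ccccc2)c(OCc2ccccc2)c1)[C@H](O[Si](C(C)C)(C(C)C)C(C)C)Cc1c(F)cc(OCc2ccccc2)cc1OCc1ccccc1 | intermediate
21 | mixed ether: dimer of 8 in which the lower C4 (4β) carries the C1 oxygen of 20 instead of the arylthio group | CC(C)(C)[Si](C)(C)O[C@@H]1[C@@H](c2c(OCc4ccccc4)c(Br)c3c(c2OCc2ccccc2)[C@H](O[C@H](c2ccc(OCc4ccccc4)c(OCc4ccccc4)c2)[C@H](O[Si](C(C)C)(C(C)C)C(C)C)Cc2c(F)cc(OCc4ccccc4)cc2OCc2ccccc2)[C@@H](O[Si](C)(C)C(C)(C)C)[C@@H](c2ccc(OCc4ccccc4)c(OCc4ccccc4)c2)O3)c2c(OCc3ccccc3)c(Br)c(OCc3ccccc3)c(Br)c2O[C@@H]1c1ccc(OCc2ccccc2)c(OCc2ccccc2)c1 | intermediate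
22 | 21 lithiated at the C–H between F and OBn of the fluoroarene ring (not isolated) | CC(C)(C)[Si](C)(C)O[C@@H]1[C@@H](c2c(OCc4ccccc4)c(Br)c3c(c2OCc2ccccc2)[C@H](O[C@H](c2ccc(OCc4ccccc4)c(OCc4ccccc4)c2)[C@H](O[Si](C(C)C)(C(C)C)C(C)C)Cc2c(F)c([Li])c(OCc4ccccc4)cc2OCc2ccccc2)[C@@H](O[Si](C)(C)C(C)(C)C)[C@@H](c2ccc(OCc4ccccc4)c(OCc4ccccc4)c2)O3)c2c(OCc3ccccc3)c(Br)c(OCc3ccccc3)c(Br)c2O[C@@H]1c1ccc(OCc2ccccc2)c(OCc2ccccc2)c1 | intermediate
23 | aryne from 22 by loss of LiF, triple bond between the future C8 and C8a (not isolated) | CC(C)(C)[Si](C)(C)O[C@@H]1[C@@H](c2c(OCc4ccccc4)c(Br)c3c(c2OCc2ccccc2)[C@H](O[C@H](c2ccc(OCc4ccccc4)c(OCc4ccccc4)c2)[C@H](O[Si](C(C)C)(C(C)C)C(C)C)CC2=C(OCc4ccccc4)C=C(OCc4ccccc4)C#C2)[C@@H](O[Si](C)(C)C(C)(C)C)[C@@H](c2ccc(OCc4ccccc4)c(OCc4ccccc4)c2)O3)c2c(OCc3ccccc3)c(Br)c(OCc3ccccc3)c(Br)c2O[C@@H]1c1ccc(OCc2ccccc2)c(OCc2ccccc2)c1 | intermediate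
24 | cyclic aryl oxonium ylide: ring C of the terminal unit closed through O+, carbanion at C8 (not isolated) | CC(C)(C)[Si](C)(C)O[C@@H]1[C@@H](c2c(OCc4ccccc4)c(Br)c3c(c2OCc2ccccc2)[C@H]([O+]2[C@H](c4ccc(OCc5ccccc5)c(OCc5ccccc5)c4)[C@H](O[Si](C(C)C)(C(C)C)C(C)C)Cc4c(OCc5ccccc5)cc(OCc5ccccc5)[c-]c42)[C@@H](O[Si](C)(C)C(C)(C)C)[C@@H](c2ccc(OCc4ccccc4)c(OCc4ccccc4)c2)O3)c2c(OCc3ccccc3)c(Br)c(OCc3ccccc3)c(Br)c2O[C@@H]1c1ccc(OCc2ccccc2)c(OCc2ccccc2)c1 | intermediate
25 | protected trimer: 6,8-dibromo-3-O-TBS-tetra-O-benzylepicatechin-(4β→6)-8-bromo-3-O-TBS-tetra-O-benzylepicatechin-(4β→8)-3-O-TIPS-tetra-O-benzylepicatechin | CC(C)(C)[Si](C)(C)O[C@@H]1[C@@H](c2c(OCc4ccccc4)c(Br)c3c(c2OCc2ccccc2)[C@H](c2c(OCc5ccccc5)cc(OCc5ccccc5)c4c2O[C@H](c2ccc(OCc5ccccc5)c(OCc5ccccc5)c2)[C@H](O[Si](C(C)C)(C(C)C)C(C)C)C4)[C@@H](O[Si](C)(C)C(C)(C)C)[C@@H](c2ccc(OCc4ccccc4)c(OCc4ccccc4)c2)O3)c2c(OCc3ccccc3)c(Br)c(OCc3ccccc3)c(Br)c2O[C@@H]1c1ccc(OCc2ccccc2)c(OCc2ccccc2)c1 | intermediate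
26 | trimer triol: 25 with three free C3 hydroxyl groups | O[C@@H]1[C@@H](c2c(OCc4ccccc4)c(Br)c3c(c2OCc2ccccc2)[C@H](c2c(OCc5ccccc5)cc(OCc5ccccc5)c4c2O[C@H](c2ccc(OCc5ccccc5)c(OCc5ccccc5)c2)[C@H](O)C4)[C@@H](O)[C@@H](c2ccc(OCc4ccccc4)c(OCc4ccccc4)c2)O3)c2c(OCc3ccccc3)c(Br)c(OCc3ccccc3)c(Br)c2O[C@@H]1c1ccc(OCc2ccccc2)c(OCc2ccccc2)c1 | intermediate
27 | 3,4,5-tris(benzyloxy)benzoyl chloride | O=C(Cl)c1cc(OCc2ccccc2)c(OCc2ccccc2)c(OCc2ccccc2)c1 | starting material
28 | tris(3,4,5-tri-O-benzylgalloyl) ester of 26 | O=C(O[C@@H]1[C@@H](c2c(OCc4ccccc4)c(Br)c3c(c2OCc2ccccc2)[C@H](c2c(OCc5ccccc5)cc(OCc5ccccc5)c4c2O[C@H](c2ccc(OCc5ccccc5)c(OCc5ccccc5)c2)[C@H](OC(=O)c2cc(OCc5ccccc5)c(OCc5ccccc5)c(OCc5ccccc5)c2)C4)[C@@H](OC(=O)c2cc(OCc4ccccc4)c(OCc4ccccc4)c(OCc4ccccc4)c2)[C@@H](c2ccc(OCc4ccccc4)c(OCc4ccccc4)c2)O3)c2c(OCc3ccccc3)c(Br)c(OCc3ccccc3)c(Br)c2O[C@@H]1c1ccc(OCc2ccccc2)c(OCc2ccccc2)c1)c1cc(OCc2ccccc2)c(OCc2ccccc2)c(OCc2ccccc2)c1 | intermediate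
29 | (−)-epicatechin 3-O-gallate-(4β→6)-(−)-epicatechin 3-O-gallate-(4β→8)-(−)-epicatechin 3-O-gallate | O=C(O[C@@H]1[C@@H](c2c(O)cc3c(c2O)[C@H](c2c(O)cc(O)c4c2O[C@H](c2ccc(O)c(O)c2)[C@H](OC(=O)c2cc(O)c(O)c(O)c2)C4)[C@@H](OC(=O)c2cc(O)c(O)c(O)c2)[C@@H](c2ccc(O)c(O)c2)O3)c2c(O)cc(O)cc2O[C@@H]1c1ccc(O)c(O)c1)c1cc(O)c(O)c(O)c1 | target

**Totals and risks**

Total step count: 18. Longest linear sequence: 11 steps (1, 2, 3, 5, 6, 7, 14, 15, 16, 17, 18; the branch of steps 8–13 joins at step 14 and is equally long).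

Steps most likely to fail:

1. Step 15 (Proposed new method). The C8 carbanion of the oxonium ylide may be protonated, or the cation may be lost by elimination, before the carbon–carbon bond forms. The silyl ether oxygen may add to the aryne in a five-membered closure. Lithiation may also occur between the two benzyloxy groups instead of next to fluorine. The fallback uses known chemistry, sets out from 20 (with 8) and comes back at 25. Alcohol 20 is treated with LiTMP (2.2 equiv, Et2O, −78 → 0 °C); the lithium alkoxide adds to the aryne at C8a (alkoxide–aryne cyclization to a chroman) and protonation at C8 should give 3-O-triisopropylsilyl-5,7,3',4'-tetra-O-benzyl-(−)-epicatechin F1. F1 is then the carbon nucleophile toward 8 under AgBF4 and the hindered pyridine, and Friedel–Crafts attack by its C8 should give 25.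

2. Step 14. C-alkylation of the electron-rich fluoroarene ring of 20 and loss of the cation by elimination may outrun O-alkylation by the hindered secondary alcohol, and traces of acid may re-ionize the benzylic ether. The fallback drops the oxygen tether, sets out from 8 and 3 and comes back at 26. Dimer thioether 8 is coupled directly with the chiral-pool monomer 3 (AgBF4, hindered pyridine, CH2Cl2); Friedel–Crafts attack by C8 of 3 should give the tris-TBS trimer F2, which is desilylated with TBAF as in step 16 to give 26.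

3. Step 7. Attack by the doubly flanked, bromine-deactivated C6 of 7 may be slow enough that the Lewis acid begins to ionize the C4–S bond of 7, which would scramble the units and lose the cation from 5 by elimination. The fallback swaps the two leaving groups, sets out from 5 and 6 and comes back at 8. Compound 5 is converted with 2,6-dimethylbenzenethiol and BF3·OEt2 into 6,8-dibromo-4β-(2,6-dimethylphenylthio)-3-O-TBS-tetra-O-benzylepicatechin F3. F3 is activated irreversibly with AgBF4 and the hindered pyridine in the presence of 6, whose 2-ethoxyethoxy group is inert without acid, to give the 4β→6 dimer with a 4β-(2-ethoxyethoxy) group on the lower unit F4. Thiol exchange on F4 (2,6-dimethylbenzenethiol, BF3·OEt2) then gives 8.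

**Further compounds**

F1 | step 15 | 3-O-triisopropylsilyl-5,7,3',4'-tetra-O-benzyl-(−)-epicatechin, (2R,3R) | CC(C)[Si](C(C)C)(C(C)C)O[C@@H]1Cc2c(OCc3ccccc3)cc(OCc3ccccc3)cc2O[C@@H]1c1ccc(OCc2ccccc2)c(OCc2ccccc2)c1
F2 | step 14 | tris-TBS trimer: 25 with TBS in place of TIPS on the terminal unit | CC(C)(C)[Si](C)(C)O[C@@H]1[C@@H](c2c(OCc4ccccc4)c(Br)c3c(c2OCc2ccccc2)[C@H](c2c(OCc5ccccc5)cc(OCc5ccccc5)c4c2O[C@H](c2ccc(OCc5ccccc5)c(OCc5ccccc5)c2)[C@H](O[Si](C)(C)C(C)(C)C)C4)[C@@H](O[Si](C)(C)C(C)(C)C)[C@@H](c2ccc(OCc4ccccc4)c(OCc4ccccc4)c2)O3)c2c(OCc3ccccc3)c(Br)c(OCc3ccccc3)c(Br)c2O[C@@H]1c1ccc(OCc2ccccc2)c(OCc2ccccc2)c1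
F3 | step 7 | 6,8-dibromo-4β-(2,6-dimethylphenylthio)-3-O-TBS-tetra-O-benzylepicatechin | CC(C)(C)[Si](C)(C)O[C@@H]1[C@@H](Sc2c(C)cccc2C)c2c(OCc3ccccc3)c(Br)c(OCc3ccccc3)c(Br)c2O[C@@H]1c1ccc(OCc2ccccc2)c(OCc2ccccc2)c1
F4 | step 7 | 4β→6 dimer as 8 but with 4β-(2-ethoxyethoxy) on the lower unit | CC(C)(C)[Si](C)(C)O[C@@H]1[C@@H](c2c(OCc4ccccc4)c(Br)c3c(c2OCc2ccccc2)[C@H](OCCOCC)[C@@H](O[Si](C)(C)C(C)(C)C)[C@@H](c2ccc(OCc4ccccc4)c(OCc4ccccc4)c2)O3)c2c(OCc3ccccc3)c(Br)c(OCc3ccccc3)c(Br)c2O[C@@H]1c1ccc(OCc2ccccc2)c(OCc2ccccc2)c1
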